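The runs are calculated with constants of no real substance; scatter was added.

The quick number starts from an easy step: partner is not among the readings, but its spending can be counted.

| flask | substrate | partner | remark | time |
|---|---|---|---|---|
| Sunday's | 7.4 mM | 8.8 mM | run made earlier |  |
| Wednesday's | 5.5 mM | 8.8 mM | run made earlier |  |
| alpha | 11 mM | 8.80 mM |  | 20 h |
| gamma | 11 mM | 11.0 mM |  | 20 h |

| run | time / h | double product / % | substrate / % | side product / % | first product / % |
|---|---|---|---|---|---|
| Sunday's | 3.00 | 4.9 | 61.8 | 0.2 | 25.1 |
| Sunday's | 6.00 | 10.1 | 44.0 | 1.6 | 25.1 |
| Sunday's | 10.0 | 14.1 | 32.4 | 1.0 | 19.0 |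
| Sunday's | 12.0 | 13.3 | 28.2 | 0 | 15.4 |
| Wednesday's | 1.00 | 0.9 | 82.4 | 0.7 | 15.9 |
| Wednesday's | 2.00 | 3.2 | 68.1 | 0.7 | 24.0 |
| Wednesday's | 5.00 | 10.2 | 45.0 | 0 | 28.3 |
| Wednesday's | 12.0 | 16.9 | 23.6 | 1.0 | 15.6 |

(readings scatter by 1 percentage point)

- the numbers in the tables scatter with a standard deviation of 1 percentage point
- on the list of suspects stand: partner + double product -> tris adduct + by-product; double product + by-product -> side product; substrate + partner -> first product + by-product; partner + first product -> double product + by-product; first product -> decomposed reagent

- which of these there is most of at the end, counted by the substrate in it, alpha (double product / side product / first product / substrate)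
- which of these there is most of at the end, counted by the substrate in it, gamma (double product / side product / first product / substrate)
- the largest of these amounts at the end, in percent of the substrate charged, alpha
- the largest of these amounts at the end, in percent of the substrate charged, gamma

Each substrate consumed takes one partner, and each double product takes a second. So n, the partner spent per substrate consumed, is one plus double product over substrate consumed. Wednesday's run had gone further than Sunday's by its last reading, and it gives n = 1.22 at 12.0 h, with tris adduct unread and left out. Carried to the new flasks, n makes partner the limiting reagent in both.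

The substrate floor F is the share of charged substrate left when partner is gone: one minus partner charge over n times substrate charge. Alpha has F = 34.5%, and gamma has 18.1%.

The approach to the floor comes from rate k·A·B, with rate constant k from Wednesday's first reading, A the substrate as a share of its charge cA, and partner B equal to n times the substrate above the floor. The ratio (A − F)/A then decays with time constant 1/(k·n·F·cA). That is 9.81 h for alpha and a slower 18.7 h for gamma. At 20 h this reckoning gives substrate 37.7% in alpha and 25.2% in gamma. With n held, double product reckons to 13.7% in alpha and 16.5% in gamma, less than substrate in each. First product in Wednesday's run had dropped to 15.6% by 12.0 h, so substrate is the pick.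

The forecast picks substrate for alpha at 36% (31% to 41%) and substrate for gamma at 25% (20% to 30%), and among its grounds stands “Each double product costs a second partner”. For alpha it stands below the reckoning here.

The flasks end with substrate at 35.9% in alpha and substrate at 25.3% in gamma.

    partner + double product → tris adduct + by-product (k = 0.00110 M⁻¹ s⁻¹)
    double product + by-product → side product (k = 3.60 × 10⁻⁴ M⁻¹ s⁻¹)
    substrate + partner → first product + by-product (k = 0.00660 M⁻¹ s⁻¹)
    partner + first product → double product + by-product (k = 0.00430 M⁻¹ s⁻¹)
    first product → decomposed reagent (k = 4.30 × 10⁻⁵ s⁻¹)

Left to 200 h, alpha holds 32.7% substrate against its reckoned floor of 34.5%, and gamma holds 19.8% against 18.1%, with partner at 0% and 0% of its charge. The neighbour flask is alpha with 22 mM of partner. With n held, its floor reckons to −63.8%, below zero, so the reckoning sets no floor there. At 20.0 h that flask holds 2.24% substrate, with 21% of its partner still unbound.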